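(Readings and results come from a simulation with constants of no real substance; scatter was added.)

Test an invariant on the earlier runs: the square of c(target) over c(starting material) times time.

common to all: gas 81 mM (held)

| run | starting material | remark | time |
|---|---|---|---|
| dawn | 0.17 M | run made earlier |  |
| winter | 0.38 M | run made earlier |  |
| flask | 0.25 M |  | 6.0 d |

| dawn: time / d | dawn: target / % | winter: time / d | winter: target / % |
|---|---|---|---|
| 0.333 | 1.9 | 0.417 | 0.2 |
| 0.833 | 2.2 | 0.625 | 1.1 |
| 1.67 | 2.0 | 1.04 | 0.7 |
| 2.50 | 2.8 | 1.67 | 1.6 |
| 4.00 | 4.1 | 3.00 | 2.1 |
| 5.00 | 4.4 | 5.00 | 2.7 |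

(scatter of a reading: 0.5 percentage points)

- at the start none of the gas is in solution
- partner is what gas becomes in solution

- amount of target at 6.0 d, in percent of the starting material charged
- concentration of partner in solution at 6.0 d, in percent of saturation

Look at the dawn run first. It read 1.9 % at 0.333 d, then gained 1.6 percentage points between 2.50 d and 5.00 d, so its rate as read fell. A rate set by starting material and partner at fixed levels gives a straight climb, and these readings bend. So I read a brake made during the run, with rate proportional to c(starting material) over c(target). Integrate that and the invariant follows. I take c(partner) close to saturation, 81 mM, as my assumption.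

Take the last dawn reading. It gives 0.0658 mM d⁻¹ for that quotient, the brake constant. Multiply it by the time, divide by c(starting material) and take the root: this flask gets 3.97 % of target at 6.0 d. Now go the second way, through the last winter reading: 0.0554 mM d⁻¹, so 3.65 %. The two runs differ in charge, yet part by 0.32 points, less than the scatter of one reading. I commit to 3.81 %.

The forecast says 4.1 % of target and partner at 40 % of saturation, reading that “consumption pulls partner below saturation”. Its yield stands above mine, and on partner we differ.

The flask gives 4.74 % of target and partner at >99.9 % of saturation.

    starting material ⇌ intermediate + leaving ligand (K = 3.81 × 10⁻⁶ M, k = 7.02 × 10⁻⁶ s⁻¹)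
    partner + intermediate → target (k = 0.00202 L mol⁻¹ s⁻¹)
    gas ⇌ partner, rate k3*(csat - [partner]) (kL = 3.01 × 10⁻⁴ s⁻¹)
    starting material + intermediate → side product (k = 3.26 × 10⁻⁵ L mol⁻¹ s⁻¹)

Gas transfer could deliver 5056 % into a solution kept empty by 6.0 d, far above the target made in this flask. Intermediate falls back 19 times faster than it goes on at 0.0328 d, a pre-equilibrium at that moment, and the back step takes leaving ligand, which stands at 0.0125 M at 6.00 d.

Now use the brake constant 0.0658 mM d⁻¹ on the neighbour flask charged with 0.062 M: it gives 7.98 % of target at 6.0 d. The simulated neighbour holds 9.47 %.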